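Readings and results were generated by integration with constants of no real substance, noise included.

I reckon by exposure.

| flask | starting material | reagent in the second phase | remark | time | volume of the second phase over the first |
|---|---|---|---|---|---|
| Monday's | 10 mM | 10 mM | run made earlier |  |  |
| Saturday's | 10 mM | 22 mM | run made earlier |  |  |
| flask | 10 mM | 15.0 mM |  | 10 min | 1.0 |

- Monday's (time / min: target / %, starting material / %): 1.50: 8, 92; 4.00: 18, 82; 8.00: 27, 69; 12.0: 33, 65
- Saturday's (time / min: target / %, starting material / %): 1.00: 7, 95; 2.00: 17, 83; 5.00: 35, 60; 12.0: 46, 44

(standard deviation of a reading: 1.5 percentage points)

- in the second phase: reagent in the second phase; everything else is in the first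
- charges count per volume of the first phase; a concentration in a rate is the amount of a species over the volume of its own phase; every rate counts per litre of the first phase
- the earlier runs hold the two phases in the same ratio of volumes as the flask asked about

- violet: doubling the amount of reagent in the second phase, all else as stated
- teal: doubling the transfer coefficient of the reagent in the second phase, all else as stated

* amount of target at 10 min, in percent of the starting material charged
* the change that raises the amount of target at 10 min, in percent of the starting material charged most ("none" if none brings more than 2 percentage points) (violet / teal / none)
* amount of target at 10 min, in percent of the starting material charged, after teal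

I assume that starting material falls in proportion to itself, times the reagent that reaches it, as in a pseudo-first-order step. The logarithm of charged over left then measures what the reagent has delivered.

The plain bracket comes first. Monday's run gave 27% at 8.00 min, with less reagent and less time than the flask. Saturday's run gave 46% at 12.0 min, with more reagent and more time. The flask should lie between them.

Now I tighten it. At 12.0 min, Monday's logarithm is 0.431 and Saturday's is 0.821, so it follows the reagent charge to the power 0.818. Monday's last two readings average 0.401. Scaled to the flask's charge, that gives 0.559, the flask's exposure, the logarithm of charged over left. So 57.2% stays. Of the starting material consumed by 12.0 min, target kept 94.3% on Monday and 82.1% on Saturday. My bracket is therefore 35.2% to 40.4%. Doubling the reagent charge multiplies exposure by 1.76. This scaling holds no transfer coefficient, so it gives me no estimate for teal.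

The forecast says 38%, inside my bracket. Its range of 34% to 42% is wider than my bracket. It also picks violet and gives 40% after teal: “Doubling transfer adds little”.

The flask gives 37.7%, with 58% of the starting material left. Violet gains 11 percentage points and teal −0.2 points, reaching 37.5%, so violet is best.

    reagent in the reaction phase ⇌ reagent in the second phase, rate k1*([reagent in the reaction phase] - [reagent in the second phase]/K1) per volume of the first phase (partition coefficient = 0.340, kL = 0.00308 /s)
    starting material + reagent in the reaction phase → target (k = 0.382 /M/s)
    reagent in the reaction phase + target → over-reacted product (k = 0.135 /M/s)
    2 reagent in the reaction phase → self-condensation product (k = 1.00 /M/s)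
    reagent in the reaction phase ⇌ dormant form (K = 0.760, k = 0.0104 /s)

The flask's true exposure is 0.545, against my 0.559. The neighbour is charged with 25 mM of starting material, with the same reagent and time. Unchanged exposure leaves 57.2% in it. It actually keeps 66.9%, an exposure of 0.402, which is less than the flask's. Its target is 30.7% of a larger charge, 7.67 mM against 3.77 mM in the flask.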